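**Plan**
- Retrosynthesis: the exocyclic C3=CH2 is traced back to a C3 carboxyl (decarboxylative Mannich). The lactone bond O1–C5 is then cut and C5 re-joined to C3, giving a cyclopropane-1,1,2-triester. Its C3–C5 and C3–C4 bonds are cut to an (E)-enal and dibenzyl bromomalonate, and the enal C=C is cut by a Wittig disconnection to 14-acetoxytetradecanal.
- Enabling feature (lactone atoms O1, carbonyl C2, C3 with the methylidene, C4 with CO2H, C5 with the chain): O1–C5 is the ring's only carbon–heteroatom bond at a stereogenic carbon, and C3 is one decarboxylation away from a malonate carbon. C3, C4 and C5 can therefore be the three carbons of a cyclopropane with C3 as its geminal diester carbon.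
- Forward: the C14 diol is desymmetrised and extended to the C16 enal; the three-membered ring is built first and then expanded to the five-membered lactone, the only ring of the target; the methylidene is installed last.
- Stereochemistry: C5 (R) comes from the face-selective conjugate addition under prolinol silyl ether catalysis and C4 (S) from the trans-selective ring closure of the same step. C4 is never touched afterwards, and C5 is carried through the ring expansion with net retention (double inversion).

Key step: step 8

Assumption: C3 of 14 and 15 is an epimerisable malonate-type centre; it is drawn trans to the C4 carboxyl and its configuration is irrelevant because step 10 removes it.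

**Step 1**
Reactants: 1 1,14-tetradecanediol
Product: 2 14-hydroxytetradecyl acetate
Conditions: Ac2O (1.0 equiv), pyridine, DMAP (cat.), THF, 0 °C to rt
Reagents that add atoms: acetic anhydride CC(=O)OC(C)=O
Why: Statistical mono-acylation of a symmetrical diol (nucleophilic acyl substitution) with one equivalent of anhydride should give the mono-acetate, separable from diol (recycled) and diacetate.

**Step 2**
Reactants: 2 14-hydroxytetradecyl acetate
Product: 3 14-oxotetradecyl acetate
Conditions: TEMPO (cat.), PhI(OAc)2 (1.1 equiv), CH2Cl2, rt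
Reagents that add atoms: none
Why: Oxoammonium-mediated (TEMPO) oxidation of a primary alcohol should stop at the aldehyde and leave the acetate untouched.

**Step 3**
Reactants: 3 14-oxotetradecyl acetate; 4 (triphenylphosphoranylidene)acetaldehyde
Product: 5 (E)-16-acetoxyhexadec-2-enal
Conditions: toluene, 80 °C
Reagents that add atoms: none
Why: Wittig reaction of the stabilised formylmethylene ylide with an aliphatic aldehyde should give the two-carbon-extended (E)-enal.

**Step 4**
Reactants: 6 dibenzyl malonate
Product: 7 dibenzyl 2-bromomalonate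
Conditions: Br2 (1.0 equiv), CH2Cl2, 0 °C to rt
Reagents that add atoms: bromine BrBr
Why: Electrophilic α-bromination of the malonate enol with one equivalent of bromine should give the monobromide.

**Step 5**
Reactants: 5 (E)-16-acetoxyhexadec-2-enal; 7 dibenzyl 2-bromomalonate
Product: 8 dibenzyl (2R,3R)-2-(13-acetoxytridecyl)-3-formylcyclopropane-1,1-dicarboxylate
Conditions: (S)-α,α-diphenylprolinol trimethylsilyl ether (20 mol %), 2,6-lutidine (1.1 equiv), CH2Cl2, 0 °C to rt
Reagents that add atoms: none
Why: Organocatalytic Michael-initiated ring closure (iminium–enamine cascade): the bromomalonate should add to the β-carbon of the (E)-iminium ion on the face away from the CPh2OTMS group, which sets the chain-bearing carbon as R, and the enamine then displaces bromide (3-exo-tet) to place the formyl group trans to the chain.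

**Step 6**
Reactants: 8 dibenzyl (2R,3R)-2-(13-acetoxytridecyl)-3-formylcyclopropane-1,1-dicarboxylate
Product: 9 1,1-dibenzyl 2-hydrogen (2R,3R)-3-(13-acetoxytridecyl)cyclopropane-1,1,2-tricarboxylate
Conditions: NaClO2, NaH2PO4, 2-methyl-2-butene, t-BuOH–H2O, 0 °C to rt
Reagents that add atoms: sodium chlorite [Na+].[O-]Cl=O
Why: Pinnick oxidation should convert the aldehyde into the acid under buffered conditions that neither epimerise the α-carbon nor open the cyclopropane.

**Step 7**
Reactants: 9 1,1-dibenzyl 2-hydrogen (2R,3R)-3-(13-acetoxytridecyl)cyclopropane-1,1,2-tricarboxylate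
Product: 10 tribenzyl (2R,3R)-3-(13-acetoxytridecyl)cyclopropane-1,1,2-tricarboxylate
Conditions: BnBr (1.1 equiv), KHCO3, DMF, rt
Reagents that add atoms: benzyl bromide BrCc1ccccc1
Why: SN2 O-alkylation of the carboxylate with benzyl bromide under weakly basic conditions should give the benzyl ester without touching the acetate.

**Step 8**
Reactants: 10 tribenzyl (2R,3R)-3-(13-acetoxytridecyl)cyclopropane-1,1,2-tricarboxylate
Product: 14 dibenzyl (3R,4S,5R)-5-(13-acetoxytridecyl)-2-oxotetrahydrofuran-3,4-dicarboxylate, via iodomalonate magnesium enolate 11 (not isolated), via benzyl ketene acetal 12 (not isolated), via lactone magnesium enolate 13 (not isolated)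
Conditions: MgI2 (1.5 equiv), THF–toluene (1:4), 70 °C, sealed tube; then aq. HCl (0.5 M), 0 °C
Reagents that add atoms: none
Why: Proposed new method: chelation of the geminal diester of 10 by MgI2 should polarise the bond between the malonate carbon (C3) and the alkyl-bearing C5, iodide opens it at C5 with inversion to the γ-iodo malonate enolate 11, the enolate oxygen displaces iodide with a second inversion to give the cyclic benzyl ketene acetal 12, and iodide then removes the benzyl group from the magnesium-activated acetal oxygen to leave the chelated enolate 13, which is protonated on work-up to 14. The closest known reaction types are the iodide- or Lewis-acid-promoted ring expansion of aryl- and vinyl-substituted cyclopropane-1,1-diesters to γ-butyrolactones (a nucleophile-assisted Cloke–Wilson rearrangement) and the acid-induced lactonisation of cyclopropane-1,1-dicarboxylic acids, neither of which has been shown for a purely alkyl donor flanked by an ester. The lactone ring closes by 5-exo-tet formation of O1–C5, and the sequence is driven by release of cyclopropane strain and the irreversible loss of benzyl iodide. C5 keeps its configuration through the double inversion, so the trans cyclopropane should give the 4,5-trans lactone, C4 is not involved, and C3 is set on protonation of 13 under thermodynamic control trans to the C4 ester. The selectivity needed is cleavage of C3–C5 and not C3–C4: both bonds are activated by the chelated malonate, but only C5, which carries the alkyl chain, can take the partial positive charge of the loose, Lewis-acid-assisted transition state, whereas C4 is deactivated by its own ester, and the weakly polar medium is chosen to favour this charge-controlled pathway.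

**Step 9**
Reactants: 14 dibenzyl (3R,4S,5R)-5-(13-acetoxytridecyl)-2-oxotetrahydrofuran-3,4-dicarboxylate
Product: 15 (3R,4S,5R)-5-(13-acetoxytridecyl)-2-oxotetrahydrofuran-3,4-dicarboxylic acid
Conditions: H2 (1 atm), 10% Pd/C, EtOAc, rt
Reagents that add atoms: none
Why: Catalytic hydrogenolysis should cleave both benzyl esters at room temperature while the acetate and the lactone stay intact, and the malonic-type acid is used directly without heating.

**Step 10**
Reactants: 15 (3R,4S,5R)-5-(13-acetoxytridecyl)-2-oxotetrahydrofuran-3,4-dicarboxylic acid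
Product: 17 (2R,3S)-2-(13-acetoxytridecyl)-4-methylidene-5-oxotetrahydrofuran-3-carboxylic acid, via Mannich base 16 (not isolated)
Conditions: aq. CH2O (37%), Et2NH, NaOAc, AcOH, rt then 60 °C
Reagents that add atoms: formaldehyde C=O
Why: Decarboxylative Mannich methylenation: the malonic-type C3–H should add to the iminium ion formed from formaldehyde and diethylamine, and Mannich base 16 should fragment with loss of CO2 and diethylamine to the exocyclic methylidene, which removes the C3 centre and leaves C4 and C5 unchanged.

**Compound list**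
1 | 1,14-tetradecanediol | OCCCCCCCCCCCCCCO | starting material
2 | 14-hydroxytetradecyl acetate | CC(=O)OCCCCCCCCCCCCCCO | intermediate
3 | 14-oxotetradecyl acetate (14-acetoxytetradecanal) | CC(=O)OCCCCCCCCCCCCCC=O | intermediate
4 | (triphenylphosphoranylidene)acetaldehyde | O=CC=P(c1ccccc1)(c1ccccc1)c1ccccc1 | starting material
5 | (E)-16-acetoxyhexadec-2-enal | CC(=O)OCCCCCCCCCCCCC/C=C/C=O | intermediate
6 | dibenzyl malonate | O=C(CC(=O)OCc1ccccc1)OCc1ccccc1 | starting material
7 | dibenzyl 2-bromomalonate | O=C(OCc1ccccc1)C(Br)C(=O)OCc1ccccc1 | intermediate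
8 | dibenzyl (2R,3R)-2-(13-acetoxytridecyl)-3-formylcyclopropane-1,1-dicarboxylate | C1(C(=O)OCc2ccccc2)(C(=O)OCc2ccccc2)[C@H](CCCCCCCCCCCCCOC(C)=O)[C@H]1C=O | intermediate
9 | 1,1-dibenzyl 2-hydrogen (2R,3R)-3-(13-acetoxytridecyl)cyclopropane-1,1,2-tricarboxylate | C1(C(=O)OCc2ccccc2)(C(=O)OCc2ccccc2)[C@H](CCCCCCCCCCCCCOC(C)=O)[C@H]1C(=O)O | intermediate
10 | tribenzyl (2R,3R)-3-(13-acetoxytridecyl)cyclopropane-1,1,2-tricarboxylate | C1(C(=O)OCc2ccccc2)(C(=O)OCc2ccccc2)[C@H](CCCCCCCCCCCCCOC(C)=O)[C@H]1C(=O)OCc2ccccc2 | intermediate
11 | iodomagnesium enolate of tribenzyl (2R,3S)-16-acetoxy-3-iodohexadecane-1,1,2-tricarboxylate | I[C@@H](CCCCCCCCCCCCCOC(C)=O)[C@H](C(C(=O)OCc1ccccc1)=C(OCc1ccccc1)O[Mg]I)C(=O)OCc1ccccc1 | intermediate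
12 | dibenzyl (4S,5R)-5-(13-acetoxytridecyl)-2-(benzyloxy)-4,5-dihydrofuran-3,4-dicarboxylate | O1C(OCc2ccccc2)=C(C(=O)OCc2ccccc2)[C@H](C(=O)OCc2ccccc2)[C@H]1CCCCCCCCCCCCCOC(C)=O | intermediate
13 | iodomagnesium enolate of dibenzyl (4S,5R)-5-(13-acetoxytridecyl)-2-oxotetrahydrofuran-3,4-dicarboxylate | I[Mg]OC(OCc2ccccc2)=C1C(=O)O[C@H](CCCCCCCCCCCCCOC(C)=O)[C@H]1C(=O)OCc2ccccc2 | intermediate
14 | dibenzyl (3R,4S,5R)-5-(13-acetoxytridecyl)-2-oxotetrahydrofuran-3,4-dicarboxylate | [C@@H]1(C(=O)OCc2ccccc2)C(=O)O[C@H](CCCCCCCCCCCCCOC(C)=O)[C@H]1C(=O)OCc2ccccc2 | intermediate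
15 | (3R,4S,5R)-5-(13-acetoxytridecyl)-2-oxotetrahydrofuran-3,4-dicarboxylic acid | [C@@H]1(C(=O)O)C(=O)O[C@H](CCCCCCCCCCCCCOC(C)=O)[C@H]1C(=O)O | intermediate
16 | (4S,5R)-5-(13-acetoxytridecyl)-3-[(diethylamino)methyl]-2-oxotetrahydrofuran-3,4-dicarboxylic acid (C3 not assigned) | CCN(CC)CC1(C(=O)O)C(=O)O[C@H](CCCCCCCCCCCCCOC(C)=O)[C@H]1C(=O)O | intermediate
17 | (2R,3S)-2-(13-acetoxytridecyl)-4-methylidene-5-oxotetrahydrofuran-3-carboxylic acid (CNP0178400.1; 4S,5R in the lactone numbering of the plan) | C=C1C(=O)O[C@H](CCCCCCCCCCCCCOC(C)=O)[C@H]1C(=O)O | target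

**Step count**
Total: 10 steps. Longest linear sequence: 9 steps (1, 2, 3, 5, 6, 7, 8, 9, 10) from 1,14-tetradecanediol; step 4 is a one-step side branch.

**Steps most likely to fail**

Step 8 (proposed method). Three processes could defeat it: iodide may attack the ester-bearing C4 (an SN2 displacement α to a carbonyl) and lead to the regioisomeric lactone; the alkyl-substituted ring may not open at a temperature the rest of the molecule tolerates; or the benzyl iodide released may C-benzylate enolate 13. The fallback uses known chemistry, sets out from aldehyde 3 and returns to the route at diacid 15. Aldehyde 3 would be combined in a boron-mediated syn-aldol reaction (Bu2BOTf, i-Pr2NEt, CH2Cl2, −78 to 0 °C) with methyl 4-[(4S)-4-benzyl-2-oxo-1,3-oxazolidin-3-yl]-4-oxobutanoate F1, itself made from (S)-4-benzyl-1,3-oxazolidin-2-one, n-BuLi and methyl 4-chloro-4-oxobutanoate. The resulting syn-aldol adduct F2 should close with loss of methanol (cat. TsOH, CH2Cl2) to the trans lactone imide F3. LiOH/H2O2 (THF–H2O, 0 °C, short contact to spare the acetate) would remove the auxiliary and give the paraconic acid F4. Carboxylation of F4 at C3 with MeOMgOCO2Me in DMF at 130 °C and acidification would give 15, from which step 10 follows unchanged. In this variant both stereocentres come from the auxiliary-controlled aldol and the ring closes at O1–C2.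

Step 5. Conjugate addition of the bulky bromomalonate to the long-chain aliphatic iminium ion may be slow, and base-induced retro-Michael opening of the formylcyclopropane to the α-malonyl enal may erode yield and enantiopurity. The fallback separates the stereo-determining addition from the ring closure; it sets out from enal 5 and dibenzyl malonate 6 and returns at aldehyde 8. Base-free conjugate addition of 6 to 5 with (S)-2-{bis[3,5-bis(trifluoromethyl)phenyl](trimethylsilyloxy)methyl}pyrrolidine in EtOH at 0 °C should give the Michael adduct dibenzyl 2-[(3R)-16-acetoxy-1-oxohexadecan-3-yl]propanedioate F5. Treatment with I2 and K2CO3 in MeCN would iodinate the malonate carbon to the iodomalonate F6, whose aldehyde enolate closes the three-membered ring by 3-exo-tet displacement of iodide to give the trans aldehyde 8.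

Step 10. Loss of CO2 from the malonic-type acid may outrun the Mannich condensation and leave the unmethylenated lactone, and the new double bond may migrate into the ring. The fallback forms the C–CH2 bond before the acids are unmasked; it sets out from lactone diester 14 and returns at target 17. Aminomethylation of the doubly activated C3–H of 14 with dimethyl(methylidene)ammonium iodide and Et3N in CH2Cl2 should give the Mannich ester dibenzyl (4S,5R)-5-(13-acetoxytridecyl)-3-[(dimethylamino)methyl]-2-oxotetrahydrofuran-3,4-dicarboxylate F7. Hydrogenolysis (H2, 10% Pd/C, EtOAc) would free the amino diacid F8, which on gentle warming in MeCN should fragment with loss of CO2 and dimethylamine to 17.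

**Further compounds**
F1 | step 8 | methyl 4-[(4S)-4-benzyl-2-oxo-1,3-oxazolidin-3-yl]-4-oxobutanoate | COC(=O)CCC(=O)N1[C@@H](Cc2ccccc2)COC1=O
F2 | step 8 | methyl (3S,4R)-17-acetoxy-3-{[(4S)-4-benzyl-2-oxo-1,3-oxazolidin-3-yl]carbonyl}-4-hydroxyheptadecanoate | COC(=O)C[C@H](C(=O)N1[C@@H](Cc2ccccc2)COC1=O)[C@H](O)CCCCCCCCCCCCCOC(C)=O
F3 | step 8 | (4S)-3-{[(2R,3S)-2-(13-acetoxytridecyl)-5-oxotetrahydrofuran-3-yl]carbonyl}-4-benzyl-1,3-oxazolidin-2-one | O=C1C[C@H](C(=O)N2[C@@H](Cc3ccccc3)COC2=O)[C@@H](CCCCCCCCCCCCCOC(C)=O)O1
F4 | step 8 | (2R,3S)-2-(13-acetoxytridecyl)-5-oxotetrahydrofuran-3-carboxylic acid | O=C1C[C@H](C(=O)O)[C@@H](CCCCCCCCCCCCCOC(C)=O)O1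
F5 | step 5 | dibenzyl 2-[(3R)-16-acetoxy-1-oxohexadecan-3-yl]propanedioate | O=CC[C@@H](CCCCCCCCCCCCCOC(C)=O)C(C(=O)OCc1ccccc1)C(=O)OCc1ccccc1
F6 | step 5 | dibenzyl 2-[(3R)-16-acetoxy-1-oxohexadecan-3-yl]-2-iodopropanedioate | O=CC[C@@H](CCCCCCCCCCCCCOC(C)=O)C(I)(C(=O)OCc1ccccc1)C(=O)OCc1ccccc1
F7 | step 10 | dibenzyl (4S,5R)-5-(13-acetoxytridecyl)-3-[(dimethylamino)methyl]-2-oxotetrahydrofuran-3,4-dicarboxylate | CN(C)CC1(C(=O)OCc2ccccc2)C(=O)O[C@H](CCCCCCCCCCCCCOC(C)=O)[C@H]1C(=O)OCc2ccccc2
F8 | step 10 | (4S,5R)-5-(13-acetoxytridecyl)-3-[(dimethylamino)methyl]-2-oxotetrahydrofuran-3,4-dicarboxylic acid | CN(C)CC1(C(=O)O)C(=O)O[C@H](CCCCCCCCCCCCCOC(C)=O)[C@H]1C(=O)O
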